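**Retrosynthetic overview**
- Propolin B ⇒ 7-O-silyl ether of the same catechol ⇒ (ortho-oxygenation of a phenol via its o-quinone) ⇒ (2S)-naringenin carrying the hydrated geranyl chain at C3'.
- Key disconnection: the aryl–CH2 bond, made by an aromatic Claisen [3,3] rearrangement of the 4'-O-(1-methyl-1-alkylallyl) ether; the para position is blocked and the two ortho positions are equivalent.
- That tertiary allyl aryl ether ⇒ Tsuji–Trost O-allylation of 7-O-TIPS-(2S)-naringenin with an (E)-allylic methyl carbonate made from geraniol (carbonate formation, then hydration of the remote alkene).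
- Rings: none is built. The chromanone bicycle and the B ring, with the only stereocentre C2 (S), are bought in (2S)-naringenin and carried through base-free steps; the only ring formed is the transient six-membered chair of the Claisen step.

Assumption: (2S)-naringenin is bought as the single enantiomer (it is sold as such and is the aglycone of the bulk citrus glycoside naringin).

**Route**

Step 1
Reactants: 1 geraniol
Product: 2 geranyl methyl carbonate
Conditions: ClCO2Me (1.2 equiv), pyridine (2 equiv), CH2Cl2, 0 °C to rt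
Reagents that add atoms: methyl chloroformate, COC(=O)Cl
Why: O-alkoxycarbonylation of the primary allylic alcohol with pyridine as HCl scavenger proceeds without allylic transposition, so the E geometry bought in geraniol is kept.

Step 2
Reactants: 2 geranyl methyl carbonate
Product: 4 (2E)-7-hydroxy-3,7-dimethyloct-2-en-1-yl methyl carbonate, via organomercurial adduct 3 (not isolated)
Conditions: Hg(OAc)2 (1.05 equiv), THF–H2O 1:1, rt, 30 min; then NaBH4, 3 M NaOH, 0 °C, 10 min
Reagents that add atoms: water, O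
Why: Oxymercuration–demercuration gives Markovnikov hydration of the electron-rich remote trisubstituted alkene only, because the 2,3-alkene is deactivated by the allylic carbonate, and the short cold borohydride step leaves the carbonate and the E alkene untouched.

Step 3
Reactants: 5 (2S)-naringenin
Product: 6 (2S)-7-O-(triisopropylsilyl)naringenin
Conditions: TIPSCl (1.05 equiv), imidazole (2.2 equiv), DMF, 0 °C, 1 h
Reagents that add atoms: triisopropylsilyl chloride, CC(C)[Si](Cl)(C(C)C)C(C)C
Why: Selective silylation of the most acidic phenol: the 7-OH (vinylogous acid, pKa about 7.5) is the one ionised by imidazole, the 5-OH is locked in a hydrogen bond to C4=O and the 4'-OH (pKa about 10) reacts more slowly, while this mild base at 0 °C does not open the pyranone ring, so C2 stays S.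

Step 4
Reactants: 6 (2S)-7-O-(triisopropylsilyl)naringenin; 4 (2E)-7-hydroxy-3,7-dimethyloct-2-en-1-yl methyl carbonate (1.1 equiv)
Product: 7 (2S)-7-O-TIPS-4'-O-(7-hydroxy-3,7-dimethyloct-1-en-3-yl)naringenin (both epimers at the ether carbon)
Conditions: Pd(PPh3)4 (3 mol %), THF, 0 °C, 30–60 min, stopped when 4 is consumed
Reagents that add atoms: none
Why: Tsuji–Trost O-allylation: decarboxylative ionisation gives a π-allylpalladium methoxide that deprotonates only the 4'-phenol (the tertiary alcohol and the chelated 5-OH stay protonated), and the phenoxide attacks the more substituted allyl terminus under kinetic control to give the tertiary ether without added base; the new ether carbon forms as both epimers, which is harmless because it becomes sp2 in step 5.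

Step 5
Reactants: 7 (2S)-7-O-TIPS-4'-O-(7-hydroxy-3,7-dimethyloct-1-en-3-yl)naringenin
Product: 9 (2S)-7-O-TIPS-3'-[(2E)-7-hydroxy-3,7-dimethyloct-2-en-1-yl]naringenin, via ortho-dienone 8 (not isolated)
Conditions: degassed PhMe, 110 °C (sealed tube, base-washed glass), 8–12 h; AgNO3–SiO2 chromatography
Reagents that add atoms: none
Why: Aromatic Claisen [3,3]-sigmatropic rearrangement through a chair transition state forms the aryl–CH2 bond at either of the two equivalent free ortho carbons (para is blocked) and the dienone rearomatises; the long chain prefers the pseudo-equatorial position only slightly, so the E alkene is the major isomer (about 2:1 expected) and the Z isomer is removed on silver nitrate silica, while C2 is untouched under these neutral conditions.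

Step 6
Reactants: 9 (2S)-7-O-TIPS-3'-[(2E)-7-hydroxy-3,7-dimethyloct-2-en-1-yl]naringenin
Product: 11 (2S)-7-O-TIPS-propolin B, via ortho-quinone 10 (not isolated)
Conditions: IBX (1.2 equiv), DMF, 0 °C to rt, 1 h; then aq. Na2S2O4, EtOAc, 0 °C
Reagents that add atoms: 2-iodoxybenzoic acid (IBX), O=C1OI(=O)(O)c2ccccc12
Why: IBX ortho-oxygenation of a phenol: ligand exchange of the 4'-OH on iodine(V) and intramolecular oxygen delivery to the only free ortho carbon give the o-quinone, which dithionite reduces at once to the catechol, while the chelated 5-OH on the acylated A ring, the silyl ether, the alkene and the tertiary alcohol do not react at this temperature.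

Step 7
Reactants: 11 (2S)-7-O-TIPS-propolin B
Product: 12 propolin B
Conditions: TBAF (1.2 equiv), AcOH (1.2 equiv), THF, 0 °C, 15 min
Reagents that add atoms: none
Why: Fluoride-mediated cleavage of the aryl silyl ether, buffered with acetic acid so that neither base-induced chalcone ring-opening (loss of the C2 configuration) nor catechol autoxidation can occur, releases the target.

**Compound list**

1 | geraniol, (2E)-3,7-dimethylocta-2,6-dien-1-ol | CC(C)=CCC/C(C)=C/CO | starting material
2 | geranyl methyl carbonate, (2E)-3,7-dimethylocta-2,6-dien-1-yl methyl carbonate | CC(C)=CCC/C(C)=C/COC(=O)OC | intermediate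
3 | organomercurial adduct, (2E)-6-(acetoxymercurio)-7-hydroxy-3,7-dimethyloct-2-en-1-yl methyl carbonate (racemic at C6) | CC(C)(O)C([Hg]OC(C)=O)CC/C(C)=C/COC(=O)OC | intermediate
4 | (2E)-7-hydroxy-3,7-dimethyloct-2-en-1-yl methyl carbonate | CC(C)(O)CCC/C(C)=C/COC(=O)OC | intermediate
5 | (2S)-naringenin, (2S)-5,7-dihydroxy-2-(4-hydroxyphenyl)chroman-4-one | Oc1ccc([C@@H]2CC(=O)c3c(O)cc(O)cc3O2)cc1 | starting material
6 | (2S)-5-hydroxy-2-(4-hydroxyphenyl)-7-(triisopropylsilyloxy)chroman-4-one | Oc1ccc([C@@H]2CC(=O)c3c(O)cc(O[Si](C(C)C)(C(C)C)C(C)C)cc3O2)cc1 | intermediate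
7 | (2S)-5-hydroxy-2-{4-[(7-hydroxy-3,7-dimethyloct-1-en-3-yl)oxy]phenyl}-7-(triisopropylsilyloxy)chroman-4-one, both epimers at the ether carbon | C=CC(C)(CCCC(C)(C)O)Oc1ccc([C@@H]2CC(=O)c3c(O)cc(O[Si](C(C)C)(C(C)C)C(C)C)cc3O2)cc1 | intermediate
8 | ortho-dienone, 6-[(2E)-7-hydroxy-3,7-dimethyloct-2-enyl]-4-[(2S)-chromanon-2-yl]cyclohexa-2,4-dien-1-one (ring sp3 carbon unassigned) | O=C1C=CC([C@@H]2CC(=O)c3c(O)cc(O[Si](C(C)C)(C(C)C)C(C)C)cc3O2)=CC1C/C=C(\C)CCCC(C)(C)O | intermediate
9 | (2S)-5-hydroxy-2-{4-hydroxy-3-[(2E)-7-hydroxy-3,7-dimethyloct-2-en-1-yl]phenyl}-7-(triisopropylsilyloxy)chroman-4-one | Oc1ccc([C@@H]2CC(=O)c3c(O)cc(O[Si](C(C)C)(C(C)C)C(C)C)cc3O2)cc1C/C=C(\C)CCCC(C)(C)O | intermediate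
10 | ortho-quinone, 3-[(2E)-7-hydroxy-3,7-dimethyloct-2-enyl]-5-[(2S)-5-hydroxy-4-oxo-7-(triisopropylsilyloxy)chroman-2-yl]-1,2-benzoquinone | O=C1C(=O)C=C([C@@H]2CC(=O)c3c(O)cc(O[Si](C(C)C)(C(C)C)C(C)C)cc3O2)C=C1C/C=C(\C)CCCC(C)(C)O | intermediate
11 | (2S)-2-{3,4-dihydroxy-5-[(2E)-7-hydroxy-3,7-dimethyloct-2-en-1-yl]phenyl}-5-hydroxy-7-(triisopropylsilyloxy)chroman-4-one | Oc1cc([C@@H]2CC(=O)c3c(O)cc(O[Si](C(C)C)(C(C)C)C(C)C)cc3O2)cc(C/C=C(\C)CCCC(C)(C)O)c1O | intermediate
12 | propolin B, (2S)-2-{3,4-dihydroxy-5-[(2E)-7-hydroxy-3,7-dimethyloct-2-en-1-yl]phenyl}-5,7-dihydroxychroman-4-one | C/C(=C\Cc1cc([C@@H]2CC(=O)c3c(O)cc(O)cc3O2)cc(O)c1O)CCCC(C)(C)O | target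

**Count**

Total steps: 7. Longest linear sequence: 6 steps (1 → 2 → 4 → 7 → 9 → 11 → 12; steps 1, 2, 4, 5, 6, 7). From naringenin it is 5 steps.

**Three steps most likely to fail**

Risk 1, step 4 (branched O-allylation). Palladium can re-ionise the tertiary aryl ether and drift to the linear primary ether, or give C-allylation. The fallback leaves π-allyl chemistry; it sets out from 6 and comes back at 7. Ethynylmagnesium bromide is added to commercial 6-hydroxy-6-methylheptan-2-one (THF, 0 °C) to give 3,7-dimethyloct-1-yne-3,7-diol F1. TFAA (2.2 equiv) and DBU in MeCN at −5 °C convert it in situ into 3,7-dimethyloct-1-yne-3,7-diyl bis(trifluoroacetate) F2. Adding 6 with CuCl2·2H2O (1 mol %) and DBU at −5 °C gives copper-catalysed propargylic substitution at the tertiary propargylic carbon only, forming the aryl propargyl ether that still carries the remote trifluoroacetate F3. Aqueous NaHCO3/MeOH work-up hydrolyses that ester to the hydroxy propargyl ether F4. Lindlar semihydrogenation (H2, Pd/CaCO3/Pb, quinoline, EtOAc) of the terminal alkyne then gives 7.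

Risk 2, step 5 (Claisen). The E/Z selectivity is intrinsically low because methyl and a primary alkyl compete for the equatorial site, and the tertiary ether can also fragment to 6 and a diene. The fallback carries the E alkene of geraniol through intact instead of creating it; it sets out from 4 and 6 and comes back at 9. Methanolysis of 4 (cat. K2CO3, MeOH, rt) gives (2E)-3,7-dimethyloct-2-ene-1,7-diol F5. A Mitsunobu reaction with 6 (PPh3, DIAD, THF, 0 °C; neutral, primary allylic OH only) gives the linear ether (2S)-7-O-TIPS-4'-O-[(2E)-7-hydroxy-3,7-dimethyloct-2-en-1-yl]naringenin F6. Montmorillonite K10 (CH2Cl2, 0 °C) then moves the whole allyl unit from oxygen to the ortho carbon by an ion-pair 1,3-shift (para is blocked), giving 9 with the bought E alkene untouched.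

Risk 3, step 6 (ortho-oxygenation). The o-quinone 10 can tautomerise to quinone methides before it is reduced: through C2–H this erodes the S configuration, and through the benzylic/allylic CH2 it leads to a chromene. The fallback avoids any quinone; it sets out from 9 and comes back at 11. Magnesium-mediated ortho-formylation (MgCl2, Et3N, paraformaldehyde, MeCN, 60 °C) at the only free position ortho to the 4'-OH gives the salicylaldehyde (2S)-7-O-TIPS-5'-formyl-3'-[(2E)-7-hydroxy-3,7-dimethyloct-2-en-1-yl]naringenin F7. Dakin oxidation (30 % H2O2, B(OH)3, THF, rt) gives the aryl formate F8, which is hydrolysed on aqueous NaHCO3 work-up to 11. The formylation uses Et3N at 60 °C, so the ee should be checked by chiral HPLC here, as it should after steps 5 and 7 of the main route.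

**Further compounds**

F1 | step 4 | 3,7-dimethyloct-1-yne-3,7-diol (racemic) | C#CC(C)(O)CCCC(C)(C)O
F2 | step 4 | 3,7-dimethyloct-1-yne-3,7-diyl bis(trifluoroacetate) | C#CC(C)(CCCC(C)(C)OC(=O)C(F)(F)F)OC(=O)C(F)(F)F
F3 | step 4 | (2S)-7-O-TIPS-4'-O-[3,7-dimethyl-7-(trifluoroacetoxy)oct-1-yn-3-yl]naringenin (both epimers) | C#CC(C)(CCCC(C)(C)OC(=O)C(F)(F)F)Oc1ccc([C@@H]2CC(=O)c3c(O)cc(O[Si](C(C)C)(C(C)C)C(C)C)cc3O2)cc1
F4 | step 4 | (2S)-7-O-TIPS-4'-O-(7-hydroxy-3,7-dimethyloct-1-yn-3-yl)naringenin (both epimers) | C#CC(C)(CCCC(C)(C)O)Oc1ccc([C@@H]2CC(=O)c3c(O)cc(O[Si](C(C)C)(C(C)C)C(C)C)cc3O2)cc1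
F5 | step 5 | (2E)-3,7-dimethyloct-2-ene-1,7-diol | CC(C)(O)CCC/C(C)=C/CO
F6 | step 5 | (2S)-7-O-TIPS-4'-O-[(2E)-7-hydroxy-3,7-dimethyloct-2-en-1-yl]naringenin | CC(C)(O)CCC/C(C)=C/COc1ccc([C@@H]2CC(=O)c3c(O)cc(O[Si](C(C)C)(C(C)C)C(C)C)cc3O2)cc1
F7 | step 6 | (2S)-7-O-TIPS-5'-formyl-3'-[(2E)-7-hydroxy-3,7-dimethyloct-2-en-1-yl]naringenin | O=Cc1cc([C@@H]2CC(=O)c3c(O)cc(O[Si](C(C)C)(C(C)C)C(C)C)cc3O2)cc(C/C=C(\C)CCCC(C)(C)O)c1O
F8 | step 6 | 3'-O-formyl derivative of 11 (aryl formate) | O=COc1cc([C@@H]2CC(=O)c3c(O)cc(O[Si](C(C)C)(C(C)C)C(C)C)cc3O2)cc(C/C=C(\C)CCCC(C)(C)O)c1O
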